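The two oxygens that flank the diaryl ether bridge, the methoxy oxygen on C1 of ring A and the hydroxyl oxygen on C2 of ring B, are read as former formyl groups. Each of these carbons lies ortho to a bridge carbon (C6 of ring A, C1 of ring B), so the ether oxygen can assist aryl migration, and the ring A formyl group first activates fluoride displacement at C6. The precursor, tetrabromo diaryl ether dialdehyde 3, comes from phenol 1 and aryl fluoride 2 in one SNAr step. One peracid operation turns both CHO groups into OH through bis-formate 4, giving bisphenol 5. Selective silylation, methylation and desilylation finish the route.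

Key step: step 2

Remark: ring A is the methoxy ring (C1 bears OMe, C2 and C4 bear Br, C6 bears the bridge oxygen) and ring B is the hydroxy ring (C1 bears the bridge oxygen, C2 bears OH, C4 and C6 bear Br). Compound 2 is assumed to be purchasable. Only the formyl group of 2 activates the displacement; the formyl group of 1 is a passenger that makes its phenoxide a weaker nucleophile. A triisopropylsilyl group is chosen over a smaller silyl group for sharper steric discrimination between the two phenols and for stability to carbonate.

Step 1
Reactants: 1 3,5-dibromosalicylaldehyde (3,5-dibromo-2-hydroxybenzaldehyde); 2 2,4-dibromo-6-fluorobenzaldehyde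
Product: 3 2,4-dibromo-6-(2,4-dibromo-6-formylphenoxy)benzaldehyde
Conditions: Cs2CO3, dry DMAc, 90 °C, under nitrogen
Reagents that add atoms: none
Why: Nucleophilic aromatic substitution (SNAr), in which the cesium phenoxide of 1 adds at the fluorine-bearing carbon of 2, the ortho formyl group stabilises the Meisenheimer adduct, and fluoride leaves much faster than the bromines that are also ortho and para to that formyl group, so near-equimolar partners and exclusion of water should give ether 3.

Step 2
Reactants: 3 2,4-dibromo-6-(2,4-dibromo-6-formylphenoxy)benzaldehyde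
Product: 5 2,4-dibromo-6-(2,4-dibromo-6-hydroxyphenoxy)phenol, via bis-formate 4 (not isolated)
Conditions: mCPBA (3 equiv), CH2Cl2, 0 °C to reflux; then K2CO3, MeOH, rt; aq. HCl work-up
Reagents that add atoms: mCPBA (3-chloroperoxybenzoic acid), OOC(=O)c1cccc(Cl)c1
Why: Twofold Baeyer–Villiger (Dakin-type) oxidation of aryl aldehydes: the peracid adds to each formyl group to give a Criegee adduct, the aryl carbon (C1 of ring A, C2 of ring B) shifts to the peroxide oxygen as 3-chlorobenzoate departs, and methanolysis of the resulting bis-formate 4 frees both phenols. The closest known reaction is the peracid conversion of ortho-alkoxy and ortho-aryloxy benzaldehydes, brominated ones included, into phenols by way of aryl formates. No ring is closed and no stereocentre is created. The selectivity required is aryl over hydride migration in both adducts (phenol instead of carboxylic acid); it should be secured by the bridge oxygen ortho to each migrating carbon (on C6 of ring A, on C1 of ring B), which stabilises the electron-deficient migrating terminus, and on ring A by the two ortho substituents that twist the formyl group out of the ring plane. Aryl bromides and the diaryl ether linkage do not react with the peracid, and the carbonate stage only transesterifies the formates.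

Step 3
Reactants: 5 2,4-dibromo-6-(2,4-dibromo-6-hydroxyphenoxy)phenol
Product: 6 2,4-dibromo-6-[2,4-dibromo-6-(triisopropylsilyloxy)phenoxy]phenol
Conditions: TIPSCl (1.05 equiv), imidazole, DMF, 0 °C to rt
Reagents that add atoms: TIPSCl (chlorotriisopropylsilane), CC(C)[Si](Cl)(C(C)C)C(C)C
Why: Site-selective silylation of a phenol under steric control, since the ring B hydroxyl (on C2) has a hydrogen on one flank (C3) whereas the ring A hydroxyl (on C1) is wedged between bromine (C2) and the aryloxy group (C6), so the bulky silyl chloride should react at the ring B hydroxyl only.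

Step 4
Reactants: 6 2,4-dibromo-6-[2,4-dibromo-6-(triisopropylsilyloxy)phenoxy]phenol
Product: 7 [3,5-dibromo-2-(3,5-dibromo-2-methoxyphenoxy)phenoxy]triisopropylsilane
Conditions: MeI, K2CO3, acetone, 40 °C
Reagents that add atoms: iodomethane, CI
Why: Williamson ether synthesis, in which the acidic ring A phenol (bromine ortho and para) is deprotonated by carbonate and methylated by iodomethane, while the hindered triisopropylsilyl aryl ether should neither cleave nor migrate under these conditions.

Step 5
Reactants: 7 [3,5-dibromo-2-(3,5-dibromo-2-methoxyphenoxy)phenoxy]triisopropylsilane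
Product: 8 3,5-dibromo-2-(3,5-dibromo-2-methoxyphenoxy)phenol (target)
Conditions: TBAF, THF, 0 °C; dilute aq. HCl work-up
Reagents that add atoms: none
Why: Fluoride-induced desilylation, in which fluoride attacks silicon to form the strong Si–F bond and releases the ring B phenoxide, protonated on work-up, leaving the methyl ether, the diaryl ether and the aryl bromides untouched.

Compound list
1 | 3,5-dibromosalicylaldehyde (3,5-dibromo-2-hydroxybenzaldehyde) | O=Cc1cc(Br)cc(Br)c1O | starting material
2 | 2,4-dibromo-6-fluorobenzaldehyde | O=Cc1c(F)cc(Br)cc1Br | starting material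
3 | 2,4-dibromo-6-(2,4-dibromo-6-formylphenoxy)benzaldehyde | O=Cc1c(Br)cc(Br)cc1Oc1c(C=O)cc(Br)cc1Br | intermediate
4 | 2,4-dibromo-6-[2,4-dibromo-6-(formyloxy)phenoxy]phenyl formate (bis-formate, formed in the flask) | O=COc1c(Br)cc(Br)cc1Oc1c(OC=O)cc(Br)cc1Br | intermediate
5 | 2,4-dibromo-6-(2,4-dibromo-6-hydroxyphenoxy)phenol | Oc1c(Br)cc(Br)cc1Oc1c(O)cc(Br)cc1Br | intermediate
6 | 2,4-dibromo-6-[2,4-dibromo-6-(triisopropylsilyloxy)phenoxy]phenol | CC(C)[Si](C(C)C)(C(C)C)Oc1cc(Br)cc(Br)c1Oc1cc(Br)cc(Br)c1O | intermediate
7 | [3,5-dibromo-2-(3,5-dibromo-2-methoxyphenoxy)phenoxy]triisopropylsilane | CC(C)[Si](C(C)C)(C(C)C)Oc1cc(Br)cc(Br)c1Oc1cc(Br)cc(Br)c1OC | intermediate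
8 | 3,5-dibromo-2-(3,5-dibromo-2-methoxyphenoxy)phenol | COc1c(Br)cc(Br)cc1Oc1c(O)cc(Br)cc1Br | target

Total step count: 5
Longest linear sequence: 5 steps (from 1 or 2 to 8)

Steps most likely to fail

Step 2. The risk is hydride instead of aryl migration in one or both Criegee adducts, or stalling after the first oxidation because the electron-poor, doubly ortho-substituted ring A aldehyde adds peracid slowly. The fallback removes the migrating hydrogen altogether; it sets out from 3 and returns at 5. Addition of MeMgBr (THF, −78 °C) to both formyl groups would give 1-{2,4-dibromo-6-[2,4-dibromo-6-(1-hydroxyethyl)phenoxy]phenyl}ethan-1-ol F1 as a mixture of diastereomers, which does not matter because both carbinol centres are oxidised next. Dess–Martin periodinane (CH2Cl2, rt) would give the diketone 1-[2-(2-acetyl-4,6-dibromophenoxy)-4,6-dibromophenyl]ethan-1-one F2. Baeyer–Villiger oxidation with trifluoroperacetic acid (trifluoroacetic anhydride, urea–hydrogen peroxide, Na2HPO4, CH2Cl2) would give the bis-acetate 2,4-dibromo-6-[2-(acetyloxy)-4,6-dibromophenoxy]phenyl acetate F3, since in an aryl methyl ketone the only competitor of the aryl group is methyl, the poorest migrating group. K2CO3 in MeOH would then release 5.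

Step 3. The risk is insufficient site discrimination in the monosilylation (reaction at the ring A hydroxyl or at both), or silyl transfer between the two neighbouring oxygens under the base of step 4. The fallback puts the methyl group in place before the ether is made and oxidises one ring at a time; it sets out from 1, bypasses 3 to 7, and returns at 8. Methylation of 1 (MeI, K2CO3, DMF, rt) would give 3,5-dibromo-2-methoxybenzaldehyde F4. Peracid oxidation (mCPBA, CH2Cl2; then K2CO3, MeOH) would pass through 3,5-dibromo-2-methoxyphenyl formate F5, formed in the flask, to 3,5-dibromo-2-methoxyphenol F6, which is ring A with its methyl ether installed. Its phenoxide (K2CO3, DMAc, 80 °C) would displace fluoride from commercial 3,5-dibromo-2-fluorobenzaldehyde (O=Cc1cc(Br)cc(Br)c1F) to give 3,5-dibromo-2-(3,5-dibromo-2-methoxyphenoxy)benzaldehyde F7. A final peracid oxidation and methanolysis, through 3,5-dibromo-2-(3,5-dibromo-2-methoxyphenoxy)phenyl formate F8 formed in the flask, would give 8.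

Step 1. The risk is slow displacement by a chelated, doubly ortho-substituted, electron-poor phenoxide, with competing attack on the formyl-activated bromines of 2 or of 3 at the temperature needed. The fallback reverses the roles of the two rings; it sets out from 2 and returns at 3. Fluoride-to-hydroxide exchange with 2-(methanesulfonyl)ethanol and NaH (DMF, 0 °C to rt) would pass through 2,4-dibromo-6-[2-(methanesulfonyl)ethoxy]benzaldehyde F9, which eliminates methanesulfonylethene in the flask to give 2,4-dibromo-6-hydroxybenzaldehyde F10. Its phenoxide has one free ortho position and would be coupled (K2CO3, DMAc, 80 °C) with commercial 3,5-dibromo-2-fluorobenzaldehyde, whose bromines are meta to the formyl group and therefore not activated, to give 3.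

Further compounds
F1 | step 2 | 1-{2,4-dibromo-6-[2,4-dibromo-6-(1-hydroxyethyl)phenoxy]phenyl}ethan-1-ol (mixture of diastereomers) | CC(O)c1c(Br)cc(Br)cc1Oc1c(C(C)O)cc(Br)cc1Br
F2 | step 2 | 1-[2-(2-acetyl-4,6-dibromophenoxy)-4,6-dibromophenyl]ethan-1-one | CC(=O)c1c(Br)cc(Br)cc1Oc1c(C(C)=O)cc(Br)cc1Br
F3 | step 2 | 2,4-dibromo-6-[2-(acetyloxy)-4,6-dibromophenoxy]phenyl acetate | CC(=O)Oc1c(Br)cc(Br)cc1Oc1c(OC(C)=O)cc(Br)cc1Br
F4 | step 3 | 3,5-dibromo-2-methoxybenzaldehyde | COc1c(Br)cc(Br)cc1C=O
F5 | step 3 | 3,5-dibromo-2-methoxyphenyl formate | COc1c(Br)cc(Br)cc1OC=O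
F6 | step 3 | 3,5-dibromo-2-methoxyphenol | COc1c(Br)cc(Br)cc1O
F7 | step 3 | 3,5-dibromo-2-(3,5-dibromo-2-methoxyphenoxy)benzaldehyde | COc1c(Br)cc(Br)cc1Oc1c(C=O)cc(Br)cc1Br
F8 | step 3 | 3,5-dibromo-2-(3,5-dibromo-2-methoxyphenoxy)phenyl formate | COc1c(Br)cc(Br)cc1Oc1c(OC=O)cc(Br)cc1Br
F9 | step 1 | 2,4-dibromo-6-[2-(methanesulfonyl)ethoxy]benzaldehyde | CS(=O)(=O)CCOc1cc(Br)cc(Br)c1C=O
F10 | step 1 | 2,4-dibromo-6-hydroxybenzaldehyde | O=Cc1c(O)cc(Br)cc1Br
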